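**Plan**
- Retrosynthesis: the N1–sulfonyl bond is cut last. N1–C2 and C3–Br are then cut together, which opens the pyrrole ring to an ortho-ethynyl sulfonanilide. Further back lie the sulfonamide N–S bond, the alkynyl C–Si bond, the amine (from nitro), the aryl–alkyne bond at the future C3a, and the C–I bond (from an aryl amine).
- Enabling feature: in the pyrrole ring (N1, C2, C3, C3a, C7a) the C3 bromine and N1 sit trans across C2=C3. This is the pattern left by anti addition of nitrogen (on C7a) and bromine to an ethynyl group on C3a.
- Forward: the benzene ring is bought with the future C4 and C6 bromines in place. The alkyne is attached by cross-coupling, and the only ring formed, the pyrrole, closes in step 6 together with entry of the third bromine.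
- Stereochemistry: the target is planar and has no stereocentre, so nothing has to be set or protected.

Key step: step 6

Assumption: the target is achiral, so the request for a single enantiomer is met trivially and all SMILES carry no stereodescriptors. Compounds 1, 4 and 8 are taken as commercial.

**Route**

Step 1
Reactants: 1 2,4-dibromo-6-nitroaniline
Product: 3 1,5-dibromo-2-iodo-3-nitrobenzene, via 2,4-dibromo-6-nitrobenzenediazonium hydrogen sulfate 2 (not isolated)
Conditions: NaNO2, conc. H2SO4, AcOH, 0–10 °C; then aq. KI, 0 °C→rt
Reagents that add atoms: potassium iodide, [K+].[I-]; sodium nitrite, [Na+].[O-]N=O, and sulfuric acid, OS(O)(=O)=O (these two leave atoms only in 2)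
Why: This weakly basic aniline is diazotised by nitrosylsulfuric acid and the diazonium ion is reduced by iodide itself (Sandmeyer-type iododediazoniation, no copper needed), so iodine replaces NH2 at the carbon that will carry the alkyne.

Step 2
Reactants: 3 1,5-dibromo-2-iodo-3-nitrobenzene; 4 trimethylsilylacetylene
Product: 5 ((2,4-dibromo-6-nitrophenyl)ethynyl)trimethylsilane
Conditions: PdCl2(PPh3)2 (cat.), CuI (cat.), Et3N, THF, rt
Reagents that add atoms: none
Why: Sonogashira coupling; the C–I bond, activated by the ortho nitro group, should undergo oxidative addition at room temperature while the two C–Br bonds (both meta to nitro) stay intact, and the silyl cap prevents double coupling.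

Step 3
Reactants: 5 ((2,4-dibromo-6-nitrophenyl)ethynyl)trimethylsilane
Product: 6 3,5-dibromo-2-((trimethylsilyl)ethynyl)aniline
Conditions: Fe powder, NH4Cl, EtOH–H2O, 70 °C
Reagents that add atoms: none
Why: Béchamp-type iron reduction under near-neutral conditions converts nitro to amine by electron transfer and should spare the aryl bromides, the triple bond and the C–Si bond, all of which catalytic hydrogenation would endanger.

Step 4
Reactants: 6 3,5-dibromo-2-((trimethylsilyl)ethynyl)aniline
Product: 7 3,5-dibromo-2-ethynylaniline
Conditions: K2CO3 (cat.), MeOH–THF, rt
Reagents that add atoms: none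
Why: Base-catalysed methanolysis of the alkynyl C–Si bond (protodesilylation) is fast at room temperature and leaves the aniline and the aryl bromides untouched.

Step 5
Reactants: 7 3,5-dibromo-2-ethynylaniline; 8 4-toluenesulfonyl chloride
Product: 9 N-(3,5-dibromo-2-ethynylphenyl)-4-methylbenzenesulfonamide
Conditions: pyridine, CH2Cl2, 0 °C→rt
Reagents that add atoms: none
Why: N-Sulfonylation of the aniline with pyridine as nucleophilic catalyst and acid scavenger should stop at the mono-sulfonamide and supplies the acidic N–H and the arene-deactivating group that the cyclisation needs.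

Step 6
Reactants: 9 N-(3,5-dibromo-2-ethynylphenyl)-4-methylbenzenesulfonamide
Product: 10 3,4,6-tribromo-1-tosyl-1H-indole
Conditions: NBS (1.05 equiv), NaHCO3, MeCN, 0 °C→rt, dark
Reagents that add atoms: N-bromosuccinimide, O=C1CCC(=O)N1Br
Why: NBS transfers Br+ to the ethynyl group to give a bridged bromonium ion (π-complex), the ortho sulfonamide nitrogen opens it anti at the terminal carbon, and loss of the N–H proton to succinimide anion leaves the aromatic N-sulfonylindole with N1–C2 and C3–Br made in one operation. The closest known reaction type is the 5-endo-dig halocyclisation of 2-alkynyl sulfonanilides and N,N-dialkyl-2-alkynylanilines to 3-haloindoles with I2 or N-halosuccinimides, here carried over to bromine and an unsubstituted alkyne terminus. The pyrrole ring closes in the 5-endo-dig mode, the only one open to the nitrogen because attack at the internal carbon would give a four-membered ring, so bromine must end up on C3. No stereocentre is formed. The step needs chemoselectivity for addition across the triple bond over bromination of the acetylenic C–H, of nitrogen and of the arenes: silver- and amine-free conditions with only solid bicarbonate keep the acetylide pathway closed, any N–Br species formed is itself a reversible Br+ donor, and the ring bromines plus the sulfonyl group deactivate both arenes towards NBS. Using one equivalent of NBS at low temperature in the dark should limit dibromide formation and radical side reactions.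

Step 7
Reactants: 10 3,4,6-tribromo-1-tosyl-1H-indole
Product: 11 3,4,6-tribromo-1H-indole
Conditions: 2 M aq. NaOH, THF–MeOH, 40 °C; then aq. NH4Cl
Reagents that add atoms: none
Why: Hydroxide attacks sulfur of the N-sulfonyl group (sulfonamide hydrolysis) and the N–S bond should break readily because the tribromoindolide is a stabilised leaving group, while the aryl and C3 bromides are inert to aqueous base at this temperature.

**Compound list**
1 | 2,4-dibromo-6-nitroaniline | Nc1c(Br)cc(Br)cc1[N+](=O)[O-] | starting material
2 | 2,4-dibromo-6-nitrobenzenediazonium hydrogen sulfate | N#[N+]c1c(Br)cc(Br)cc1[N+](=O)[O-].OS(=O)(=O)[O-] | intermediate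
3 | 1,5-dibromo-2-iodo-3-nitrobenzene | Ic1c(Br)cc(Br)cc1[N+](=O)[O-] | intermediate
4 | trimethylsilylacetylene | C#C[Si](C)(C)C | starting material
5 | ((2,4-dibromo-6-nitrophenyl)ethynyl)trimethylsilane | C[Si](C)(C)C#Cc1c(Br)cc(Br)cc1[N+](=O)[O-] | intermediate
6 | 3,5-dibromo-2-((trimethylsilyl)ethynyl)aniline | C[Si](C)(C)C#Cc1c(Br)cc(Br)cc1N | intermediate
7 | 3,5-dibromo-2-ethynylaniline | C#Cc1c(Br)cc(Br)cc1N | intermediate
8 | 4-toluenesulfonyl chloride | Cc1ccc(cc1)S(Cl)(=O)=O | starting material
9 | N-(3,5-dibromo-2-ethynylphenyl)-4-methylbenzenesulfonamide | C#Cc1c(Br)cc(Br)cc1NS(=O)(=O)c1ccc(C)cc1 | intermediate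
10 | 3,4,6-tribromo-1-tosyl-1H-indole | Cc1ccc(cc1)S(=O)(=O)n1cc(Br)c2c(Br)cc(Br)cc21 | intermediate
11 | 3,4,6-tribromo-1H-indole | Brc1cc(Br)c2c(Br)c[nH]c2c1 | target

**Count**
Total steps: 7. Longest linear sequence: 7 steps (1 → 11).

**Steps most likely to fail**

Step 6. The risk is that bromine transfer to the acetylenic C–H or to nitrogen outruns addition across the triple bond, or that the electron-poor alkyne does not engage NBS at all. The fallback sets out from 9 and comes back at 10, and it separates ring closure from bromination. Copper(II)-catalysed 5-endo-dig hydroamination of 9 (Cu(OAc)2, 1,2-dichloroethane, reflux) should give 4,6-dibromo-1-tosyl-1H-indole F1. Electrophilic aromatic bromination of F1 at C3 (Br2, CH2Cl2 or DMF, 0 °C→rt) should then give 10.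

Step 2. The risk is slow transmetalation at a C–I bond flanked by bromine and nitro, which would let copper-mediated homocoupling of the silylacetylene and insertion into a C–Br bond compete. The fallback sets out from 3 and comes back at 7. A copper- and amine-free Stille coupling of 3 with tributyl(ethynyl)stannane (Pd(PPh3)4, toluene, 80 °C) should give 1,5-dibromo-2-ethynyl-3-nitrobenzene F2 directly. Iron/ammonium chloride reduction of F2 then leads to 7, bypassing the silylated intermediates 5 and 6.

Step 5. The risk is sluggish sulfonylation of the weakly nucleophilic aniline combined with over-sulfonylation, giving a mixture of mono- and bis-sulfonylated material. The fallback sets out from 7 and comes back at 9. Sulfonylation is driven to completion with excess 8 (Et3N, DMAP, CH2Cl2) to give N-(3,5-dibromo-2-ethynylphenyl)-4-methyl-N-tosylbenzenesulfonamide F3. One sulfonyl group of this activated sulfonimide is then cleaved selectively with 1 M aq. NaOH in THF at room temperature, which should stop at the sulfonamide anion and give 9 on acidification.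

**Further compounds**
F1 | step 6 | 4,6-dibromo-1-tosyl-1H-indole | Cc1ccc(cc1)S(=O)(=O)n1ccc2c(Br)cc(Br)cc21
F2 | step 2 | 1,5-dibromo-2-ethynyl-3-nitrobenzene | C#Cc1c(Br)cc(Br)cc1[N+](=O)[O-]
F3 | step 5 | N-(3,5-dibromo-2-ethynylphenyl)-4-methyl-N-tosylbenzenesulfonamide | C#Cc1c(Br)cc(Br)cc1N(S(=O)(=O)c1ccc(C)cc1)S(=O)(=O)c1ccc(C)cc1
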